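**Strategy.** The cyclopropane bond C1–C10 is shared by the three- and ten-membered rings, and C1 bears the tertiary carbinol C2 (bicyclo[8.1.0]undecene numbering): a cyclopropylcarbinol, the water adduct of a homoallyl cation. The precursor is therefore an eleven-membered (3E,7E)-cycloundecadienyl mesylate of the humulene type, assembled from neryl boronate and a chiral iododienal by allylboration (quaternary carbon and carbinol) and B-alkyl Suzuki ring closure. On buffered solvolysis the E alkene displaces the neighbouring mesylate: one operation forms C1–C10, closes the cyclopropane, contracts the ring to the ten-membered one and sets C10, C1 and C2. Side-chain epoxidation, isomerisation and peroxide displacement complete the route.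

Key step: step 10

Assumption: (R)-TRIP, (R)-3,3'-bis(2,4,6-triisopropylphenyl)-1,1'-binaphthyl-2,2'-diyl hydrogen phosphate, is taken to deliver boron-bound allyl and allenyl groups to the Re face of aldehydes (its enantiomer to the Si face) and the D-fructose-derived Shi ketone to give (R)-epoxides from RCH=CMe2; but-2-ynal is taken as purchased, and 2-methoxyprop-2-yl hydroperoxide is made beforehand by ozonolysis of 2,3-dimethylbut-2-ene in methanol.

Step 1
Reactants: 1 neryl acetate
Product: 2 2-[(2Z)-3,7-dimethylocta-2,6-dien-1-yl]-4,4,5,5-tetramethyl-1,3,2-dioxaborolane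
Conditions: B2pin2, Pd2(dba)3 (2.5 mol %), DMSO, 50 °C
Reagents that add atoms: bis(pinacolato)diboron, CC1(C)OB(OC1(C)C)B1OC(C)(C)C(C)(C)O1
Why: Miyaura-type palladium-catalysed borylation of an allylic acetate puts boron on the unhindered terminus of the π-allyl intermediate, and the Z geometry should survive because syn–anti exchange at the fully substituted allyl terminus is slow.

Step 2
Reactants: 3 but-2-ynal; 4 allenylboronic acid pinacol ester
Product: 6 (4S)-hepta-1,5-diyn-4-ol, via pinacol borate ester 5 (not isolated)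
Conditions: (S)-TRIP (5 mol %), 4 Å MS, toluene, 0 °C; aq. NaHCO3 work-up
Reagents that add atoms: none
Why: Chiral-phosphoric-acid-catalysed propargylation of an aldehyde, in which the acid organises boronate and aldehyde in a closed six-membered transition state and the (S) acid should send the allenyl γ-carbon to the Si face to give the (S) carbinol.

Step 3
Reactants: 6 (4S)-hepta-1,5-diyn-4-ol
Product: 7 tert-butyl[(4S)-hepta-1,5-diyn-4-yloxy]dimethylsilane
Conditions: TBSCl, imidazole, DMF, 0 °C to rt
Reagents that add atoms: tert-butyldimethylsilyl chloride, CC(C)(C)[Si](C)(C)Cl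
Why: Standard silylation of a secondary alcohol, which leaves the stereocentre untouched.

Step 4
Reactants: 7 silyl ether of the diynol; 8 oxirane
Product: 11 (3E,6S)-6-[(tert-butyldimethylsilyl)oxy]-4-methylnon-3-en-7-yn-1-ol, via alkenyl(dimethyl)alane 9 (not isolated), via lithium alkenylalanate 10 (not isolated)
Conditions: Me3Al, Cp2ZrCl2 (0.25 equiv), CH2Cl2, 0 °C to rt; then n-BuLi, THF, −78 °C; then oxirane, −78 °C to rt; aq. KNaC4H4O6 (potassium sodium tartrate) work-up
Reagents that add atoms: trimethylaluminium, C[Al](C)C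
Why: Negishi zirconium-catalysed carboalumination adds methyl and aluminium syn across the terminal alkyne only (the internal alkyne reacts far more slowly), which fixes the E trisubstituted alkene, and the derived alanate opens oxirane with retention of alkene geometry.

Step 5
Reactants: 11 enynol
Product: 13 (3E,6S,7E)-6-[(tert-butyldimethylsilyl)oxy]-8-iodo-4-methylnona-3,7-dien-1-ol, via alkenylzirconocene chloride 12 (not isolated)
Conditions: Cp2Zr(H)Cl (3 equiv, one consumed by the hydroxyl), THF, rt to 45 °C; then I2, 0 °C; aq. Na2S2O3 work-up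
Reagents that add atoms: iodine, II
Why: Hydrozirconation with the Schwartz reagent is a syn addition that, after equilibration with excess reagent, places zirconium on the less hindered methyl-bearing alkyne carbon remote from the silyloxy group, so iodinolysis with retention gives the (E)-2-iodoalkene while the trisubstituted alkene stays inert.

Step 6
Reactants: 13 iododienol
Product: 14 (3E,6S,7E)-6-[(tert-butyldimethylsilyl)oxy]-8-iodo-4-methylnona-3,7-dienal
Conditions: Dess–Martin periodinane, NaHCO3, CH2Cl2, 0 °C; used without storage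
Reagents that add atoms: none
Why: Buffered Dess–Martin oxidation should give the β,γ-unsaturated aldehyde without acid- or base-induced migration of the alkene into conjugation.

Step 7
Reactants: 14 iododienal; 2 neryl pinacol boronate
Product: 16 (6S,7S,9E,12S,13E)-12-[(tert-butyldimethylsilyl)oxy]-6-ethenyl-14-iodo-2,6,10-trimethylpentadeca-2,9,13-trien-7-ol, via pinacol borate ester 15 (not isolated)
Conditions: (R)-TRIP (10 mol %), 4 Å MS, toluene, −20 °C to rt; aq. NaHCO3 work-up
Reagents that add atoms: none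
Why: Allylboration through a closed chair (Zimmerman–Traxler) transition state, in which the Z geometry of 2 places the homoprenyl chain syn to the new hydroxyl and so fixes the quaternary carbon relative to the carbinol, while the (R) acid should direct attack to the Re face of the aldehyde to give the (6S,7S) isomer, any minor diastereomer being separable because C12 is already set.

Step 8
Reactants: 16 open-chain homoallylic alcohol
Product: 18 (1S,3E,6S,7E,11S)-6-[(tert-butyldimethylsilyl)oxy]-4,8,11-trimethyl-11-(4-methylpent-3-en-1-yl)cycloundeca-3,7-dien-1-ol, via B-alkyl-9-BBN borane 17 (not isolated)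
Conditions: 9-BBN (3 equiv), THF, rt; then slow addition to PdCl2(dppf) (20 mol %), AsPh3, Cs2CO3, DMF/THF/H2O, 50 °C, about 1 mM
Reagents that add atoms: none
Why: 9-BBN hydroborates only the monosubstituted vinyl group (the trisubstituted alkenes and the iodoalkene are inert), and intramolecular B-alkyl Suzuki–Miyaura coupling with the vinyl iodide proceeds with retention to close the eleven-membered (E,E)-diene ring, a comparatively unstrained ring of the humulene type.

Step 9
Reactants: 18 cycloundecadienol
Product: 19 (1S,3E,6S,7E,11S)-6-[(tert-butyldimethylsilyl)oxy]-4,8,11-trimethyl-11-(4-methylpent-3-en-1-yl)cycloundeca-3,7-dien-1-yl methanesulfonate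
Conditions: MsCl, Et3N, CH2Cl2, −20 °C; used directly
Reagents that add atoms: methanesulfonyl chloride, CS(=O)(=O)Cl
Why: Mesylation with MsCl and Et3N works on hindered secondary alcohols and leaves the configuration at C1 unchanged.

Step 10
Reactants: 19 cycloundecadienyl mesylate
Product: 20 (1S,2S,4S,5E,9S,10S)-4-[(tert-butyldimethylsilyl)oxy]-2,6,9-trimethyl-9-(4-methylpent-3-en-1-yl)bicyclo[8.1.0]undec-5-en-2-ol
Conditions: acetone/H2O (3:1), 2,6-lutidine (3 equiv), 45 °C
Reagents that add atoms: water, O
Why: Warming the mesylate in buffered aqueous acetone ionises C1–OMs of 19 with participation of the homoallylic C3=C4 π bond (homoallyl-to-cyclopropylcarbinyl rearrangement, the reaction type of the 3,5-cyclosteroid solvolysis of cholesteryl sulfonates): C3 bonds to C1 from the rear as the sulfonate leaves and the tertiary cyclopropylcarbinyl cation at C4 is captured by water. The cyclopropane closes in 3-exo-tet fashion, and because the two carbons joined are 1,3-related members of the eleven-membered ring, the same bond contracts that ring to the ten-membered ring, so both rings of the bicyclo[8.1.0] core arise together. C10 of 20 is set by inversion at the mesylate carbon; C1 by the alkene face that keeps the quaternary C9 and C2 trans on the new ring, the arrangement also preferred in open-chain closures of this type; C2 by anti addition across the E alkene, water entering the non-rotating bisected cation on its peripheral face, remote from the new C1–C10 bond. The step needs homoallylic participation to outrun 1,2-shift at the neopentyl centre and attack by the C7=C8 or side-chain alkenes, which the adjacency and trisubstitution of C3=C4 and the inductive deactivation of C7=C8 by its allylic silyl ether should secure. Capture at the tertiary carbon is kinetically favoured, and the 2,6-lutidine buffer prevents acid-induced return of the tertiary cyclopropylcarbinol to homoallyl products.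

Step 11
Reactants: 20 bicyclic carbinol with prenyl side chain
Product: 21 (1S,2S,4S,5E,9R,10S)-4-[(tert-butyldimethylsilyl)oxy]-9-{2-[(2R)-3,3-dimethyloxiran-2-yl]ethyl}-2,6,9-trimethylbicyclo[8.1.0]undec-5-en-2-ol
Conditions: D-fructose-derived Shi ketone (0.3 equiv), Oxone (2KHSO5·KHSO4·K2SO4), K2CO3, Bu4NHSO4, MeCN/dimethoxymethane/aq. Na2B4O7 buffer, 0 °C, stopped short of full conversion
Reagents that add atoms: potassium peroxymonosulfate (Oxone), [K+].OOS(=O)(=O)[O-]
Why: Shi asymmetric epoxidation, in which the chiral dioxirane attacks the unhindered, electron-rich prenyl alkene through a spiro transition state to give the (R)-epoxide under reagent control, while the ring alkene is shielded by the ring and the neighbouring silyl ether and deactivated by its allylic oxygen.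

Step 12
Reactants: 21 side-chain epoxide
Product: 22 (1S,2S,4S,5E,9R,10S)-4-[(tert-butyldimethylsilyl)oxy]-9-[(3R)-3-hydroxy-4-methylpent-4-en-1-yl]-2,6,9-trimethylbicyclo[8.1.0]undec-5-en-2-ol
Conditions: Et2Al(TMP) (4 equiv, from Et2AlCl and LiTMP), toluene, 0 °C; aq. KNaC4H4O6 work-up
Reagents that add atoms: none
Why: Aluminium-amide-mediated isomerisation of a trisubstituted epoxide to an allylic alcohol removes a methyl proton syn to the breaking tertiary C–O bond and gives the isopropenyl carbinol, and since the C–O bond at the stereocentre is not broken the (R) configuration is kept.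

Step 13
Reactants: 22 allylic alcohol
Product: 23 (3R)-1-[(1S,2S,4S,5E,9R,10S)-4-[(tert-butyldimethylsilyl)oxy]-2-hydroxy-2,6,9-trimethylbicyclo[8.1.0]undec-5-en-9-yl]-4-methylpent-4-en-3-yl methanesulfonate
Conditions: Ms2O, Et3N, CH2Cl2, −30 °C; used directly
Reagents that add atoms: methanesulfonic anhydride, CS(=O)(=O)OS(C)(=O)=O
Why: The secondary allylic hydroxyl is sulfonylated far faster than the hindered tertiary cyclopropylcarbinol, and the anhydride avoids chloride that could displace the allylic mesylate.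

Step 14
Reactants: 23 allylic mesylate
Product: 24 (1S,2S,4S,5E,9R,10S)-4-[(tert-butyldimethylsilyl)oxy]-9-{(3S)-3-[(2-methoxypropan-2-yl)peroxy]-4-methylpent-4-en-1-yl}-2,6,9-trimethylbicyclo[8.1.0]undec-5-en-2-ol
Conditions: 2-methoxyprop-2-yl hydroperoxide, CsOH·H2O, DMF, 0 °C
Reagents that add atoms: 2-methoxyprop-2-yl hydroperoxide, COC(C)(C)OO
Why: SN2 alkylation of the caesium salt of a ketal-protected hydroperoxide by the secondary sulfonate proceeds with inversion to the (S) peroxide, which is carried on as its base-stable monoperoxyketal.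

Step 15
Reactants: 24 silyl-protected peroxyketal
Product: 25 (1S,2S,4S,5E,9R,10S)-9-{(3S)-3-[(2-methoxypropan-2-yl)peroxy]-4-methylpent-4-en-1-yl}-2,6,9-trimethylbicyclo[8.1.0]undec-5-ene-2,4-diol
Conditions: TBAF, AcOH (1:1), THF, 0 °C to rt
Reagents that add atoms: none
Why: Fluoride cleaves the silyl ether, the peroxyketal is stable to fluoride, and buffering with acetic acid suppresses base-induced (Kornblum–DeLaMare) fragmentation of the peroxide.

Step 16
Reactants: 25 diol
Product: 26 (1S,2S,4S,5E,9R,10S)-2-hydroxy-9-{(3S)-3-[(2-methoxypropan-2-yl)peroxy]-4-methylpent-4-en-1-yl}-2,6,9-trimethylbicyclo[8.1.0]undec-5-en-4-yl acetate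
Conditions: Ac2O, pyridine, DMAP (cat.), CH2Cl2, 0 °C to rt
Reagents that add atoms: acetic anhydride, CC(=O)OC(C)=O
Why: Acylation takes only the secondary allylic hydroxyl, because the tertiary cyclopropylcarbinol is too hindered to react and the hydroperoxide is masked.

Step 17
Reactants: 26 acetate peroxyketal
Product: 27 (1S,2S,4S,5E,9R,10S)-2-hydroxy-9-[(3S)-3-hydroperoxy-4-methylpent-4-en-1-yl]-2,6,9-trimethylbicyclo[8.1.0]undec-5-en-4-yl acetate (target)
Conditions: AcOH/THF/H2O (4:2:1), rt
Reagents that add atoms: none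
Why: Mild acid hydrolysis of the monoperoxyketal releases the hydroperoxide without touching the acetate or ionising the tertiary cyclopropylcarbinol.

**Compound list**

1 | neryl acetate, (2Z)-3,7-dimethylocta-2,6-dien-1-yl acetate | CC(C)=CCC/C(C)=C\COC(C)=O | starting material
2 | neryl pinacol boronate, 2-[(2Z)-3,7-dimethylocta-2,6-dien-1-yl]-4,4,5,5-tetramethyl-1,3,2-dioxaborolane | CC(C)=CCC/C(C)=C\CB1OC(C)(C)C(C)(C)O1 | intermediate
3 | but-2-ynal | CC#CC=O | starting material
4 | allenylboronic acid pinacol ester, 4,4,5,5-tetramethyl-2-(propa-1,2-dien-1-yl)-1,3,2-dioxaborolane | C=C=CB1OC(C)(C)C(C)(C)O1 | starting material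
5 | pinacol borate ester of 6, 2-[(4S)-hepta-1,5-diyn-4-yloxy]-4,4,5,5-tetramethyl-1,3,2-dioxaborolane | CC#C[C@@H](OB1OC(C)(C)C(C)(C)O1)CC#C | intermediate (not isolated)
6 | (4S)-hepta-1,5-diyn-4-ol | CC#C[C@@H](O)CC#C | intermediate
7 | tert-butyl[(4S)-hepta-1,5-diyn-4-yloxy]dimethylsilane | CC#C[C@@H](O[Si](C)(C)C(C)(C)C)CC#C | intermediate
8 | oxirane | C1CO1 | starting material
9 | {(1E,4S)-4-[(tert-butyldimethylsilyl)oxy]-2-methylhept-1-en-5-yn-1-yl}dimethylalane | CC#C[C@@H](O[Si](C)(C)C(C)(C)C)C/C(C)=C/[Al](C)C | intermediate (not isolated)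
10 | lithium butyl{(1E,4S)-4-[(tert-butyldimethylsilyl)oxy]-2-methylhept-1-en-5-yn-1-yl}dimethylalanate | CC#C[C@@H](O[Si](C)(C)C(C)(C)C)C/C(C)=C/[Al-](C)(C)CCCC.[Li+] | intermediate (not isolated)
11 | (3E,6S)-6-[(tert-butyldimethylsilyl)oxy]-4-methylnon-3-en-7-yn-1-ol | CC#C[C@@H](O[Si](C)(C)C(C)(C)C)C/C(C)=C/CCO | intermediate
12 | alkenylzirconocene chloride from 11 (chlorozirconocene on C8, trans to C6; hydroxyl as its chlorozirconocene alkoxide) | Cl[Zr](C1C=CC=C1)(C1C=CC=C1)/C(C)=C/[C@@H](O[Si](C)(C)C(C)(C)C)C/C(C)=C/CCO[Zr](Cl)(C1C=CC=C1)C1C=CC=C1 | intermediate (not isolated)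
13 | (3E,6S,7E)-6-[(tert-butyldimethylsilyl)oxy]-8-iodo-4-methylnona-3,7-dien-1-ol | I/C(C)=C/[C@@H](O[Si](C)(C)C(C)(C)C)C/C(C)=C/CCO | intermediate
14 | (3E,6S,7E)-6-[(tert-butyldimethylsilyl)oxy]-8-iodo-4-methylnona-3,7-dienal | I/C(C)=C/[C@@H](O[Si](C)(C)C(C)(C)C)C/C(C)=C/CC=O | intermediate
15 | pinacol borate ester of 16 (O-Bpin at C7) | CC(C)=CCC[C@@](C)(C=C)[C@@H](OB1OC(C)(C)C(C)(C)O1)C/C=C(C)/C[C@H](O[Si](C)(C)C(C)(C)C)/C=C(C)/I | intermediate (not isolated)
16 | (6S,7S,9E,12S,13E)-12-[(tert-butyldimethylsilyl)oxy]-6-ethenyl-14-iodo-2,6,10-trimethylpentadeca-2,9,13-trien-7-ol | CC(C)=CCC[C@@](C)(C=C)[C@@H](O)C/C=C(C)/C[C@H](O[Si](C)(C)C(C)(C)C)/C=C(C)/I | intermediate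
17 | B-alkyl-9-BBN borane from 16 (9-borabicyclo[3.3.1]nonan-9-yl on the terminal carbon of the former vinyl group) | CC(C)=CCC[C@@](C)(CCB1C2CCCC1CCC2)[C@@H](O)C/C=C(C)/C[C@H](O[Si](C)(C)C(C)(C)C)/C=C(C)/I | intermediate (not isolated)
18 | (1S,3E,6S,7E,11S)-6-[(tert-butyldimethylsilyl)oxy]-4,8,11-trimethyl-11-(4-methylpent-3-en-1-yl)cycloundeca-3,7-dien-1-ol | CC(C)=CCC[C@@]1(C)CC/C(C)=C/[C@@H](O[Si](C)(C)C(C)(C)C)C/C(C)=C/C[C@@H]1O | intermediate
19 | (1S,3E,6S,7E,11S)-6-[(tert-butyldimethylsilyl)oxy]-4,8,11-trimethyl-11-(4-methylpent-3-en-1-yl)cycloundeca-3,7-dien-1-yl methanesulfonate | CC(C)=CCC[C@@]1(C)CC/C(C)=C/[C@@H](O[Si](C)(C)C(C)(C)C)C/C(C)=C/C[C@@H]1OS(C)(=O)=O | intermediate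
20 | (1S,2S,4S,5E,9S,10S)-4-[(tert-butyldimethylsilyl)oxy]-2,6,9-trimethyl-9-(4-methylpent-3-en-1-yl)bicyclo[8.1.0]undec-5-en-2-ol | CC(C)=CCC[C@@]1(C)CC/C(C)=C/[C@@H](O[Si](C)(C)C(C)(C)C)C[C@](C)(O)[C@H]2C[C@@H]21 | intermediate
21 | (1S,2S,4S,5E,9R,10S)-4-[(tert-butyldimethylsilyl)oxy]-9-{2-[(2R)-3,3-dimethyloxiran-2-yl]ethyl}-2,6,9-trimethylbicyclo[8.1.0]undec-5-en-2-ol | CC3(C)O[C@@H]3CC[C@@]1(C)CC/C(C)=C/[C@@H](O[Si](C)(C)C(C)(C)C)C[C@](C)(O)[C@H]2C[C@@H]21 | intermediate
22 | (1S,2S,4S,5E,9R,10S)-4-[(tert-butyldimethylsilyl)oxy]-9-[(3R)-3-hydroxy-4-methylpent-4-en-1-yl]-2,6,9-trimethylbicyclo[8.1.0]undec-5-en-2-ol | C=C(C)[C@@H](CC[C@@]1(C)CC/C(C)=C/[C@@H](O[Si](C)(C)C(C)(C)C)C[C@](C)(O)[C@H]2C[C@@H]21)O | intermediate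
23 | (3R)-1-[(1S,2S,4S,5E,9R,10S)-4-[(tert-butyldimethylsilyl)oxy]-2-hydroxy-2,6,9-trimethylbicyclo[8.1.0]undec-5-en-9-yl]-4-methylpent-4-en-3-yl methanesulfonate | C=C(C)[C@@H](CC[C@@]1(C)CC/C(C)=C/[C@@H](O[Si](C)(C)C(C)(C)C)C[C@](C)(O)[C@H]2C[C@@H]21)OS(C)(=O)=O | intermediate
24 | (1S,2S,4S,5E,9R,10S)-4-[(tert-butyldimethylsilyl)oxy]-9-{(3S)-3-[(2-methoxypropan-2-yl)peroxy]-4-methylpent-4-en-1-yl}-2,6,9-trimethylbicyclo[8.1.0]undec-5-en-2-ol | C=C(C)[C@H](CC[C@@]1(C)CC/C(C)=C/[C@@H](O[Si](C)(C)C(C)(C)C)C[C@](C)(O)[C@H]2C[C@@H]21)OOC(C)(C)OC | intermediate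
25 | (1S,2S,4S,5E,9R,10S)-9-{(3S)-3-[(2-methoxypropan-2-yl)peroxy]-4-methylpent-4-en-1-yl}-2,6,9-trimethylbicyclo[8.1.0]undec-5-ene-2,4-diol | C=C(C)[C@H](CC[C@@]1(C)CC/C(C)=C/[C@@H](O)C[C@](C)(O)[C@H]2C[C@@H]21)OOC(C)(C)OC | intermediate
26 | (1S,2S,4S,5E,9R,10S)-2-hydroxy-9-{(3S)-3-[(2-methoxypropan-2-yl)peroxy]-4-methylpent-4-en-1-yl}-2,6,9-trimethylbicyclo[8.1.0]undec-5-en-4-yl acetate | C=C(C)[C@H](CC[C@@]1(C)CC/C(C)=C/[C@@H](OC(C)=O)C[C@](C)(O)[C@H]2C[C@@H]21)OOC(C)(C)OC | intermediate
27 | (1S,2S,4S,5E,9R,10S)-2-hydroxy-9-[(3S)-3-hydroperoxy-4-methylpent-4-en-1-yl]-2,6,9-trimethylbicyclo[8.1.0]undec-5-en-4-yl acetate | C=C(C)[C@H](CC[C@@]1(C)CC/C(C)=C/[C@@H](OC(C)=O)C[C@](C)(O)[C@H]2C[C@@H]21)OO | target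

**Totals.** Total step count: 17. Longest linear sequence: 16 steps (steps 2 to 17, from but-2-ynal); step 1 is the one-step branch to the boronate.

**Steps most likely to fail**

Step 10 (key step). After ionisation the cation may be intercepted across the ring by the C7=C8 alkene or by the side-chain alkene, may suffer a 1,2-shift at the neopentyl centre, or the ring may impose the alkene face that leads to cis fusion. The fallback makes the same bond before the ring exists, where closures of this kind are trans-selective for steric reasons. Setting out from 16, mesylation (MsCl, Et3N) would give the open-chain homoallylic mesylate F1. Buffered solvolysis (acetone/H2O, 2,6-lutidine) would give the open-chain trans-cyclopropyl carbinol F2. Hydroboration of its vinyl group with 9-BBN would give the B-alkyl-9-BBN borane F3, not isolated, and B-alkyl Suzuki–Miyaura macrocyclisation (PdCl2(dppf), AsPh3, Cs2CO3, high dilution) would close the ten-membered ring directly and come back to the route at 20.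

Step 8. Slow ring closure may let the alkylborane protodeboronate or the alkylpalladium intermediate undergo β-hydride elimination, and intermolecular coupling may give oligomers. The fallback is a macrocyclic Mizoroki–Heck reaction that needs no boron. Setting out from 16, Pd(OAc)2, Bu4NCl and K2CO3 in DMF at high dilution would join the vinyl iodide to the terminal carbon of the vinyl group; the quaternary neighbour leaves only one direction for β-hydride elimination, which would give the eleven-membered (3E,7E,9E)-trienol F4. Chemoselective diimide reduction of its only disubstituted alkene (2-nitrobenzenesulfonylhydrazide, Et3N, CH2Cl2) would come back to the route at 18.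

Step 14. The peroxide anion may attack the alkene terminus (SN2'), may act as a base and eliminate to the diene, or the allylic mesylate may ionise; each erodes regio- and stereochemical integrity. The fallback introduces the hydroperoxide by a Schenck ene reaction with singlet oxygen and accepts lower selectivity. Setting out from 20, desilylation (TBAF, AcOH) would give the prenyl diol F5, and acetylation (Ac2O, pyridine) the prenyl allylic acetate F6. Photooxygenation (O2, tetraphenylporphyrin, visible light, CH2Cl2, −20 °C) should favour the prenyl group over the acetate-deactivated ring alkene and would give 27 together with its side-chain epimer and the tertiary hydroperoxide regioisomer, from which 27 would be separated by HPLC.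

Further compounds
F1 | step 10 | (6S,7S,9E,12S,13E)-12-[(tert-butyldimethylsilyl)oxy]-6-ethenyl-14-iodo-2,6,10-trimethylpentadeca-2,9,13-trien-7-yl methanesulfonate | CC(C)=CCC[C@@](C)(C=C)[C@@H](OS(C)(=O)=O)C/C=C(C)/C[C@H](O[Si](C)(C)C(C)(C)C)/C=C(C)/I
F2 | step 10 | (2S,4S,5E)-4-[(tert-butyldimethylsilyl)oxy]-2-{(1S,2S)-2-[(3S)-3,7-dimethylocta-1,6-dien-3-yl]cyclopropyl}-6-iodohept-5-en-2-ol | CC(C)=CCC[C@@](C)(C=C)[C@H]1C[C@@H]1[C@@](C)(O)C[C@H](O[Si](C)(C)C(C)(C)C)/C=C(C)/I
F3 | step 10 | B-alkyl-9-BBN borane from F2 (9-borabicyclo[3.3.1]nonan-9-yl on the terminal carbon of the former vinyl group) | CC(C)=CCC[C@@](C)(CCB3C4CCCC3CCC4)[C@H]1C[C@@H]1[C@@](C)(O)C[C@H](O[Si](C)(C)C(C)(C)C)/C=C(C)/I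
F4 | step 8 | (1S,3E,6S,7E,9E,11S)-6-[(tert-butyldimethylsilyl)oxy]-4,8,11-trimethyl-11-(4-methylpent-3-en-1-yl)cycloundeca-3,7,9-trien-1-ol | CC(C)=CCC[C@@]1(C)/C=C/C(C)=C/[C@@H](O[Si](C)(C)C(C)(C)C)C/C(C)=C/C[C@@H]1O
F5 | step 14 | (1S,2S,4S,5E,9S,10S)-2,6,9-trimethyl-9-(4-methylpent-3-en-1-yl)bicyclo[8.1.0]undec-5-ene-2,4-diol | CC(C)=CCC[C@@]1(C)CC/C(C)=C/[C@@H](O)C[C@](C)(O)[C@H]2C[C@@H]21
F6 | step 14 | (1S,2S,4S,5E,9S,10S)-2-hydroxy-2,6,9-trimethyl-9-(4-methylpent-3-en-1-yl)bicyclo[8.1.0]undec-5-en-4-yl acetate | CC(C)=CCC[C@@]1(C)CC/C(C)=C/[C@@H](OC(C)=O)C[C@](C)(O)[C@H]2C[C@@H]21
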